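**Numbering used throughout.** Ring: C1 (OAc), C2 (OH), C3 (H), C4 (OH), C5 (H), C6 (chain). Chain: C1' to C17', counted from the ring. Compounds 1 to 20 are defined in the steps and in the compound list.

## Analysis of the target

Ardisiphenol C 20 is a benzene ring oxygenated at C1, C2 and C4, with an acetate on C1, free hydroxyls on C2 and C4, hydrogens on C3 and C5 and an unbranched C17 chain on C6. The chain runs through seven methylenes (C1' to C7'), two double bonds (C8'=C9' and C11'=C12') separated by the single methylene C10', and a pentyl end. There is no stereogenic carbon; the only stereo-elements are the two double bonds, which are independent of each other, must both be Z and can be set in one operation. The aryl acetate sits next to the free C2 hydroxyl, so base can hydrolyse it or move it to O2. Without the acetate the ring is a hydroxyhydroquinone that oxidises in air, and the doubly allylic C10' is prone to autoxidation and to isomerisation into conjugation. The real difficulty is telling three phenolic oxygens apart: the acetate is on the most hindered one, between the chain and O2, where selective acylation of a triol would not place it. The strategy rests on two features: C2–C3–C4–C5 is a four-carbon unit oxygenated at its first and third carbons, which is the pattern of an acetoacetate-derived diene, and C1 and C6 are two adjacent ring carbons that can come from an alkyne. If C1 first carries an acetyl group, that group activates the alkyne for ring formation and is afterwards turned into the acetate in place.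

## Retrosynthetic reasoning

**20 to 19.** The last operation only uncovers O2 and O4. Silyl ethers are chosen because they come off with buffered fluoride, without base, so the neighbouring acetate on O1 is neither cleaved nor shifted.

**19 to 18.** The two Z double bonds are traced back to the two triple bonds of a skipped diyne. No skeletal bond is cut; only the oxidation level of the chain changes. This is done because the preceding step uses a peracid, which would epoxidise alkenes but reacts only sluggishly with alkynes. A single syn semi-hydrogenation then sets both geometries.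

**18 to 16.** The C1–O bond is traced back to a C1–acetyl bond by a Baeyer–Villiger oxidation. The acetate is thus generated on C1 and nowhere else, and no selective acylation among three phenols is needed. The forward step needs aryl migration to beat methyl migration, which the electron-rich, doubly ortho-substituted ring should ensure.

**16 to 15.** The silyl groups on O2 and O4 are placed on the free acylresorcinol 15. They keep the ring from being oxidised by the peracid and fix which oxygens end up free.

**15 to 9 and 13.** This is the ring disconnection. Bonds C1–C2 and C5–C6 are cut, which divides the benzene ring into the four-carbon diene 13 (C2 to C5 with both oxygens) and the two alkyne carbons of ynone 9 (C1 with its acetyl, C6 with the chain). Cutting here uses the native polarity of both pieces: the CH2 end of 13 is nucleophilic and the chain-bearing carbon of 9 is electrophilic, so the orientation is not in doubt. The forward reaction has to form both bonds and then aromatise by expelling the methoxy group of the ketal carbon.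

**13 to 11 to 10.** The diene 13 is the doubly O-silylated form of methyl acetoacetate 10. The first silyl group goes onto the enol oxygen to give 11, and the second is placed on the dienolate 12 that γ-deprotonation of 11 provides.

**9 to 5 and 6.** The bond between the carbonyl carbon and the alkyne (C2–C3 of 9) is cut, giving the terminal alkyne 5 and the Weinreb amide 6. The acylation goes through the lithium acetylide 7 and the chelate 8, and stops at the ketone.

**5 to 1 and 2.** The sp–sp3 bond C11–C12 of 5 is cut, giving the symmetric diyne 1 and the propargylic bromide 2. A copper-mediated coupling, running through 3 and 4, builds the skipped diyne without strong base. The symmetry of 1 is handled by using it in excess.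

## Alternatives that were turned down

Alternative 1: Aryne route. The disconnection cuts C6–C1' and C1–O at once and leads back to an aryne spanning C1 and C6. In the forward key step, 2-bromo-1-fluoro-3,5-bis(methoxymethoxy)benzene A2 undergoes halogen–magnesium exchange at bromine and loses fluoride on warming. The Grignard reagent [(8Z,11Z)-heptadeca-8,11-dienyl]magnesium bromide A3 then adds at C6, remote from the C2 alkoxy group, so that the aryl anion sits at C1 beside that oxygen. Borylation and peroxide oxidation in the same pot give 2-[(8Z,11Z)-heptadeca-8,11-dienyl]-4,6-bis(methoxymethoxy)phenol A1.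
- For it: two bonds, including the difficult C1–O bond, are made in one flask. The Z,Z-diene is brought in intact, so there is no alkyne coupling and no semi-hydrogenation. In A1 the oxygen on C1 is born free and distinct from O2 and O4. From A1 only acetylation and acetal removal remain, so on step count after the key step this route is stronger than the chosen one.
- Against it: A3 needs a C17 halide that is not a catalogue compound, and A2 needs several steps of regiocontrolled halogenation. The aryne can also react with the chain alkenes (ene reaction, [2+2]) or with the product arylmagnesium. The final removal of two methoxymethyl ethers needs protic or Lewis acid next to an aryl acetate that can transesterify or migrate.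
- Comparison: the risk is spread over precursor synthesis, key step and last step. The chosen route uses two easily made partners, gets the C1 oxygen from the same acetyl group that activates the dienophile, and ends with a deprotection orthogonal to the acetate.

Alternative 2: Polyketide-type aldol aromatisation. The disconnection cuts the ring bond C1–C6. In the forward key step a tertiary amine or carbonate base makes the dioxinone α-carbon of 6-[(12Z,15Z)-2,4-dioxohenicosa-12,15-dienyl]-2,2-dimethyl-1,3-dioxin-4-one A5 attack the chain ketone. Dehydration gives 5-[(8Z,11Z)-heptadeca-8,11-dienyl]-7-hydroxy-2,2-dimethyl-1,3-benzodioxin-4-one A4.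
- For it: the chain of A5 comes from linoleic acid A6, and A6 supplies C6 and the whole C17 chain with both Z alkenes already in place. On chain sourcing this is clearly stronger than the chosen route. The aromatisation of A5 is mild, and O2 (in the acetonide) is distinguished from O4 (free).
- Against it: C1 of A4 carries a carboxyl carbon where the target has oxygen. The exchange means degrading the ester to a ketone or aldehyde and then oxidising with peracid or peroxide in the presence of the skipped diene. A peracid would epoxidise both alkenes. Alkaline peroxide spares them but leaves O1 free beside O2 on an unprotected, air-sensitive ring, so the two oxygens can no longer be told apart.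
- Comparison: four or more extra steps after A4 lead back to the selectivity problem the target poses. The chosen route delivers C1 directly as a methyl ketone and carries the chain as alkynes so that the peracid step is possible.

Alternative 3: Photochemical Wolff benzannulation. The disconnection takes apart four of the six ring bonds: C5–C6 by the Wolff shift, C2–C3 and C4–C5 by ketene–alkyne [2+2], and C1–C2 by electrocyclisation. Only C3–C4 (the alkyne) and C1–C6 (the enol acetate double bond) are carried in. In the forward key step [(10Z,13Z)-2-(2-diazoacetyl)nonadeca-1,10,13-trienyl] acetate A8 is irradiated with tert-butoxyethyne A9 and then heated. Wolff shift, [2+2] addition, four-electron ring opening and six-electron ring closure follow one another to give 4-tert-butoxy-2-[(8Z,11Z)-heptadeca-8,11-dienyl]-6-hydroxyphenyl acetate A7.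
- For it: all four substituents arrive in one operation, with the acetate already on C1 and the hydroxyl free on C2, so no oxidation-state change is needed. Regiocontrol comes from the polarity of the ynol ether A9, and from A7 only tert-butyl removal remains. On directness it is stronger than the chosen route.
- Against it: A8 is an enol acetate and a diazo ketone at once, needs several steps, and is not a typical substrate for this annulation. A9 is not sold and fragments on warming in the temperature range of the thermal stage. A7 is heated with the acetate next to a free hydroxyl, which invites O1 to O2 migration. Strong acid for the tert-butyl ether generates cations beside an electron-rich ring and a skipped diene. The carbene precursor is photolysed in the presence of two alkenes.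
- Comparison: the chosen route relies on a long-established diene and purely thermal ground-state chemistry, at the cost of four steps after the ring is made.

Key step: step 5

## Route

Remark on the chemistry: undeca-1,10-diyne 1 is taken to be purchasable. Compounds 11, 12 and 13 are used as mixtures of double-bond isomers, and 8, 14 and 17 are racemic at a centre that does not survive the step, so their SMILES carry no stereodescriptor.

Step 1
Reactants: 1 undeca-1,10-diyne; 2 1-bromooct-2-yne
Product: 5 nonadeca-1,10,13-triyne, via 1-iodooct-2-yne 3 (not isolated), via undeca-1,10-diyn-1-ylcopper 4 (not isolated)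
Conditions: CuI, NaI, K2CO3, DMF, rt, 1 in fourfold excess
Reagents that add atoms: none
Why: Copper-mediated sp–sp3 coupling of a terminal alkyne with a propargylic halide, the standard entry to skipped diynes without strong base; NaI makes the more reactive iodide 3 and CuI/K2CO3 the copper acetylide 4. The excess of 1 suppresses double coupling and is distilled back.

Step 2
Reactants: 5 nonadeca-1,10,13-triyne; 6 N-methoxy-N-methylacetamide
Product: 9 henicosa-3,12,15-triyn-2-one, via nonadeca-1,10,13-triyn-1-yllithium 7 (not isolated), via lithium aminal alkoxide 8 (not isolated)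
Conditions: n-BuLi (1.0 equiv), THF, −78 °C; then 6, −78 to 0 °C; aq. NH4Cl
Reagents that add atoms: none
Why: Weinreb ketone synthesis; the terminal C–H is far more acidic than the doubly propargylic CH2, so one equivalent of base at −78 °C should give only acetylide 7. Chelate 8 holds the adduct until the quench, so no second addition occurs.

Step 3
Reactants: 10 methyl acetoacetate
Product: 11 methyl 3-(trimethylsilyloxy)but-2-enoate
Conditions: TMSCl, Et3N, hexane, rt
Reagents that add atoms: chlorotrimethylsilane, C[Si](C)(C)Cl
Why: Silyl enol ether formation on the enol of a β-keto ester; the double-bond geometry is irrelevant because it is lost later.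

Step 4
Reactants: 11 methyl 3-(trimethylsilyloxy)but-2-enoate
Product: 13 1-methoxy-1,3-bis(trimethylsilyloxy)buta-1,3-diene, via lithium dienolate 12 (not isolated)
Conditions: LiN(i-Pr)2, THF, −78 °C; then TMSCl, −78 to 0 °C
Reagents that add atoms: chlorotrimethylsilane, C[Si](C)(C)Cl
Why: γ-Deprotonation of the silyl enol ether gives the cross-conjugated dienolate 12, which is trapped on oxygen (silyl ketene acetal formation). The moisture-sensitive diene is used directly after bulb-to-bulb distillation.

Step 5
Reactants: 9 henicosa-3,12,15-triyn-2-one; 13 1-methoxy-1,3-bis(trimethylsilyloxy)buta-1,3-diene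
Product: 15 1-[2-(heptadeca-8,11-diynyl)-4,6-dihydroxyphenyl]ethanone, via cyclohexa-1,4-diene cycloadduct 14 (not isolated)
Conditions: toluene, 80 °C, 13 in threefold excess; then 1 M HCl, THF, rt
Reagents that add atoms: none
Why: Normal-electron-demand, strongly asynchronous [4+2] cycloaddition: the CH2 terminus of 13 (largest HOMO coefficient) bonds to the chain-bearing β-carbon of the ynone (C5–C6) and the ketene acetal carbon closes onto the acetyl-bearing α-carbon (C1–C2). The closest known reaction type is the Diels–Alder addition of 1,1,3-trioxygenated butadienes to acetylenic esters and ketones with aromatisation to resorcylates and acylresorcinols. The six-membered ring is closed by the intermolecular cycloaddition itself, both ring bonds forming in one suprafacial event to give the 1,4-cyclohexadiene 14. On acid work-up the mixed methyl silyl ketal at C2 is desilylated to a hemiketal that expels methanol, the resulting cross-conjugated dienone tautomerises through its C5 hydrogen, and the remaining silyl ether is hydrolysed, so the ring aromatises to 15 with the C2 hydroxyl hydrogen-bonded to the acetyl group. No lasting stereocentre is formed; the ketal carbon of 14 arises without control and is destroyed on aromatisation. The step needs regioselectivity, chemoselectivity and the cycloaddition mode: the orientation follows from the matched polarisation of the two partners, only the conjugated triple bond of the three is electron-poor enough to react, and the absence of any Lewis acid should keep the reaction from diverting to a Michael–aldol closure onto the acetyl carbonyl.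

Step 6
Reactants: 15 1-[2-(heptadeca-8,11-diynyl)-4,6-dihydroxyphenyl]ethanone
Product: 16 1-[2,4-bis(tert-butyldimethylsilyloxy)-6-(heptadeca-8,11-diynyl)phenyl]ethanone
Conditions: TBSCl, imidazole, DMF, rt to 45 °C
Reagents that add atoms: tert-butyldimethylsilyl chloride, CC(C)(C)[Si](C)(C)Cl
Why: Silyl ether formation on both phenols; the hydrogen-bonded ortho hydroxyl reacts slowly, hence excess reagent and gentle warming. The ethers shield the ring from the peracid and fix which oxygens are free at the end.

Step 7
Reactants: 16 1-[2,4-bis(tert-butyldimethylsilyloxy)-6-(heptadeca-8,11-diynyl)phenyl]ethanone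
Product: 18 [2,4-bis(tert-butyldimethylsilyloxy)-6-(heptadeca-8,11-diynyl)phenyl] acetate, via Criegee adduct 17 (not isolated)
Conditions: m-CPBA, Na2HPO4, CH2Cl2, 0 °C to rt
Reagents that add atoms: 3-chloroperoxybenzoic acid, OOC(=O)c1cccc(Cl)c1
Why: Baeyer–Villiger oxidation; in adduct 17 the electron-rich, doubly ortho-substituted aryl group migrates in preference to methyl, so the acetate forms on C1 only. Isolated triple bonds react with peracids far more slowly than double bonds, which is why the chain is still a diyne here.

Step 8
Reactants: 18 [2,4-bis(tert-butyldimethylsilyloxy)-6-(heptadeca-8,11-diynyl)phenyl] acetate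
Product: 19 [2,4-bis(tert-butyldimethylsilyloxy)-6-[(8Z,11Z)-heptadeca-8,11-dienyl]phenyl] acetate
Conditions: H2 (1 atm), Pd/CaCO3 poisoned with Pb(OAc)2, quinoline, EtOAc/hexane, rt
Reagents that add atoms: none
Why: Semi-hydrogenation of the Lindlar type; syn delivery of hydrogen on the poisoned palladium surface sets both Z double bonds (C8'=C9' and C11'=C12') at once. Hydrogen uptake is followed and the reaction stopped at two equivalents.

Step 9
Reactants: 19 [2,4-bis(tert-butyldimethylsilyloxy)-6-[(8Z,11Z)-heptadeca-8,11-dienyl]phenyl] acetate
Product: 20 ardisiphenol C, [2-[(8Z,11Z)-heptadeca-8,11-dienyl]-4,6-dihydroxyphenyl] acetate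
Conditions: HF·pyridine, pyridine, THF, 0 °C to rt
Reagents that add atoms: none
Why: Fluoride cleavage of aryl silyl ethers under buffered, non-basic conditions; the acetate on O1 should neither hydrolyse nor move to the freed O2. A neutral work-up and quick chromatography keep it that way.

## Compound list

1 | undeca-1,10-diyne | C#CCCCCCCCC#C | starting material
2 | 1-bromooct-2-yne | CCCCCC#CCBr | starting material
3 | 1-iodooct-2-yne | CCCCCC#CCI | intermediate
4 | undeca-1,10-diyn-1-ylcopper | [Cu]C#CCCCCCCCC#C | intermediate
5 | nonadeca-1,10,13-triyne | C#CCCCCCCCC#CCC#CCCCCC | intermediate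
6 | N-methoxy-N-methylacetamide | CON(C)C(C)=O | starting material
7 | nonadeca-1,10,13-triyn-1-yllithium | [Li]C#CCCCCCCCC#CCC#CCCCCC | intermediate
8 | lithium 2-[methoxy(methyl)amino]henicosa-3,12,15-triyn-2-olate (racemic) | CC(O[Li])(N(C)OC)C#CCCCCCCCC#CCC#CCCCCC | intermediate
9 | henicosa-3,12,15-triyn-2-one | CC(=O)C#CCCCCCCCC#CCC#CCCCCC | intermediate
10 | methyl acetoacetate (methyl 3-oxobutanoate) | COC(=O)CC(C)=O | starting material
11 | methyl 3-(trimethylsilyloxy)but-2-enoate (E/Z mixture) | COC(=O)C=C(C)O[Si](C)(C)C | intermediate
12 | lithium 1-methoxy-3-(trimethylsilyloxy)buta-1,3-dien-1-olate | C=C(O[Si](C)(C)C)C=C(OC)O[Li] | intermediate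
13 | 1-methoxy-1,3-bis(trimethylsilyloxy)buta-1,3-diene (mixture of ketene acetal isomers) | C=C(O[Si](C)(C)C)C=C(OC)O[Si](C)(C)C | intermediate
14 | 1-[2-(heptadeca-8,11-diynyl)-6-methoxy-4,6-bis(trimethylsilyloxy)cyclohexa-1,4-dien-1-yl]ethanone (racemic) | CC(=O)C1=C(CCCCCCCC#CCC#CCCCCC)CC(O[Si](C)(C)C)=CC1(OC)O[Si](C)(C)C | intermediate
15 | 1-[2-(heptadeca-8,11-diynyl)-4,6-dihydroxyphenyl]ethanone | CCCCCC#CCC#CCCCCCCCc1cc(O)cc(O)c1C(C)=O | intermediate
16 | 1-[2,4-bis(tert-butyldimethylsilyloxy)-6-(heptadeca-8,11-diynyl)phenyl]ethanone | CCCCCC#CCC#CCCCCCCCc1cc(O[Si](C)(C)C(C)(C)C)cc(O[Si](C)(C)C(C)(C)C)c1C(C)=O | intermediate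
17 | [1-[2,4-bis(tert-butyldimethylsilyloxy)-6-(heptadeca-8,11-diynyl)phenyl]-1-hydroxyethyl] 3-chlorobenzenecarboperoxoate (racemic) | CCCCCC#CCC#CCCCCCCCc1cc(O[Si](C)(C)C(C)(C)C)cc(O[Si](C)(C)C(C)(C)C)c1C(C)(O)OOC(=O)c1cccc(Cl)c1 | intermediate
18 | [2,4-bis(tert-butyldimethylsilyloxy)-6-(heptadeca-8,11-diynyl)phenyl] acetate | CCCCCC#CCC#CCCCCCCCc1cc(O[Si](C)(C)C(C)(C)C)cc(O[Si](C)(C)C(C)(C)C)c1OC(C)=O | intermediate
19 | [2,4-bis(tert-butyldimethylsilyloxy)-6-[(8Z,11Z)-heptadeca-8,11-dienyl]phenyl] acetate | CCCCC/C=C\C/C=C\CCCCCCCc1cc(O[Si](C)(C)C(C)(C)C)cc(O[Si](C)(C)C(C)(C)C)c1OC(C)=O | intermediate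
20 | ardisiphenol C, [2-[(8Z,11Z)-heptadeca-8,11-dienyl]-4,6-dihydroxyphenyl] acetate | CCCCC/C=C\C/C=C\CCCCCCCc1cc(O)cc(O)c1OC(C)=O | target

## Step count and least certain steps

Total: 9 steps. Longest linear sequence: 7 steps (steps 1, 2, 5, 6, 7, 8, 9; the diene branch, steps 3, 4 and 5 to 9, is equally long).

**Step 5 (key step).** The diene may be lost by protodesilylation or silyl migration faster than it adds to an internal, alkyl-substituted ynone. The addition may also proceed stepwise and close by aldol attack on the acetyl carbonyl, which would give the wrong ring substitution.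
Fallback, from 9 back to 15: the ynone is heated without solvent at about 120 °C with the more heat-stable 1,1-dimethoxy-3-(trimethylsilyloxy)buta-1,3-diene F1, made by enol silylation of 4,4-dimethoxybut-3-en-2-one. The adduct 1-[2-(heptadeca-8,11-diynyl)-6,6-dimethoxy-4-(trimethylsilyloxy)cyclohexa-1,4-dien-1-yl]ethanone F2 aromatises on acid work-up to 1-[2-(heptadeca-8,11-diynyl)-4-hydroxy-6-methoxyphenyl]ethanone F3. Its methoxy group ortho to the acetyl is then removed by chelation-directed cleavage with BCl3 in CH2Cl2 at low temperature, which returns 15.

**Step 7.** Peracid addition to the crowded, doubly ortho-substituted ketone may be slow. Long exposure then allows oxidation of the electron-rich ring or of the triple bonds, and acid added to speed the reaction would strip the silyl ethers.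
Fallback, from 15 to 20: the phenols are protected with triisopropylsilyl triflate and 2,6-lutidine to give 1-[2-(heptadeca-8,11-diynyl)-4,6-bis(triisopropylsilyloxy)phenyl]ethanone F4. These ethers tolerate m-CPBA accelerated by CF3CO2H, which should give [2-(heptadeca-8,11-diynyl)-4,6-bis(triisopropylsilyloxy)phenyl] acetate F5. Semi-hydrogenation as in step 8 gives [2-[(8Z,11Z)-heptadeca-8,11-dienyl]-4,6-bis(triisopropylsilyloxy)phenyl] acetate F6, and HF·pyridine then gives 20.

**Step 9.** Acetyl migration from O1 to the freed O2, or loss of the acetate, may occur during the slower cleavage of the hindered C2 silyl ether.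
Fallback, from 15 to 20: the silyl group is changed to one that leaves under mild aqueous acid without fluoride or base. Et3SiCl and imidazole give 1-[2-(heptadeca-8,11-diynyl)-4,6-bis(triethylsilyloxy)phenyl]ethanone F7. Buffered m-CPBA gives [2-(heptadeca-8,11-diynyl)-4,6-bis(triethylsilyloxy)phenyl] acetate F8. Semi-hydrogenation gives [2-[(8Z,11Z)-heptadeca-8,11-dienyl]-4,6-bis(triethylsilyloxy)phenyl] acetate F9, and AcOH/THF/water at room temperature then gives 20.

**Step 8.** Over-reduction, incomplete reduction or Z to E isomerisation on the catalyst would give mixtures that are hard to separate from 19.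
Fallback, from 18 to 19: both triple bonds are hydroborated with dicyclohexylborane in THF at 0 °C to the bis(alkenylborane) [2,4-bis(tert-butyldimethylsilyloxy)-6-[(8Z,11Z)-8,12-bis(dicyclohexylboranyl)heptadeca-8,11-dienyl]phenyl] acetate F10 (one of four regioisomers, all leading to the same product). Protonolysis of the C–B bonds with acetic acid proceeds with retention and gives 19. This is a stoichiometric syn addition that cannot over-reduce.

**Step 1.** Statistical double coupling of the symmetric diyne, and a difficult separation of three hydrocarbons, may cut the supply of 5.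
Fallback, from 2 to 5: the bromide is coupled under the same copper conditions with dec-9-yn-1-ol to give octadeca-9,12-diyn-1-ol F11, which is polar and easy to purify. Oxidation with Dess–Martin periodinane gives octadeca-9,12-diynal F12. Homologation with dimethyl (1-diazo-2-oxopropyl)phosphonate and K2CO3 in methanol then gives 5 without any statistical step.

## Further compounds

F1 | step 5 | 1,1-dimethoxy-3-(trimethylsilyloxy)buta-1,3-diene | C=C(O[Si](C)(C)C)C=C(OC)OC
F2 | step 5 | 1-[2-(heptadeca-8,11-diynyl)-6,6-dimethoxy-4-(trimethylsilyloxy)cyclohexa-1,4-dien-1-yl]ethanone | CC(=O)C1=C(CCCCCCCC#CCC#CCCCCC)CC(O[Si](C)(C)C)=CC1(OC)OC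
F3 | step 5 | 1-[2-(heptadeca-8,11-diynyl)-4-hydroxy-6-methoxyphenyl]ethanone | CCCCCC#CCC#CCCCCCCCc1cc(O)cc(OC)c1C(C)=O
F4 | step 7 | 1-[2-(heptadeca-8,11-diynyl)-4,6-bis(triisopropylsilyloxy)phenyl]ethanone | CCCCCC#CCC#CCCCCCCCc1cc(O[Si](C(C)C)(C(C)C)C(C)C)cc(O[Si](C(C)C)(C(C)C)C(C)C)c1C(C)=O
F5 | step 7 | [2-(heptadeca-8,11-diynyl)-4,6-bis(triisopropylsilyloxy)phenyl] acetate | CCCCCC#CCC#CCCCCCCCc1cc(O[Si](C(C)C)(C(C)C)C(C)C)cc(O[Si](C(C)C)(C(C)C)C(C)C)c1OC(C)=O
F6 | step 7 | [2-[(8Z,11Z)-heptadeca-8,11-dienyl]-4,6-bis(triisopropylsilyloxy)phenyl] acetate | CCCCC/C=C\C/C=C\CCCCCCCc1cc(O[Si](C(C)C)(C(C)C)C(C)C)cc(O[Si](C(C)C)(C(C)C)C(C)C)c1OC(C)=O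
F7 | step 9 | 1-[2-(heptadeca-8,11-diynyl)-4,6-bis(triethylsilyloxy)phenyl]ethanone | CCCCCC#CCC#CCCCCCCCc1cc(O[Si](CC)(CC)CC)cc(O[Si](CC)(CC)CC)c1C(C)=O
F8 | step 9 | [2-(heptadeca-8,11-diynyl)-4,6-bis(triethylsilyloxy)phenyl] acetate | CCCCCC#CCC#CCCCCCCCc1cc(O[Si](CC)(CC)CC)cc(O[Si](CC)(CC)CC)c1OC(C)=O
F9 | step 9 | [2-[(8Z,11Z)-heptadeca-8,11-dienyl]-4,6-bis(triethylsilyloxy)phenyl] acetate | CCCCC/C=C\C/C=C\CCCCCCCc1cc(O[Si](CC)(CC)CC)cc(O[Si](CC)(CC)CC)c1OC(C)=O
F10 | step 8 | [2,4-bis(tert-butyldimethylsilyloxy)-6-[(8Z,11Z)-8,12-bis(dicyclohexylboranyl)heptadeca-8,11-dienyl]phenyl] acetate | CCCCC/C(B(C1CCCCC1)C1CCCCC1)=C\C/C=C(B(C1CCCCC1)C1CCCCC1)\CCCCCCCc1cc(O[Si](C)(C)C(C)(C)C)cc(O[Si](C)(C)C(C)(C)C)c1OC(C)=O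
F11 | step 1 | octadeca-9,12-diyn-1-ol | CCCCCC#CCC#CCCCCCCCCO
F12 | step 1 | octadeca-9,12-diynal | CCCCCC#CCC#CCCCCCCCC=O
A1 | alternative 1 | 2-[(8Z,11Z)-heptadeca-8,11-dienyl]-4,6-bis(methoxymethoxy)phenol | CCCCC/C=C\C/C=C\CCCCCCCc1cc(OCOC)cc(OCOC)c1O
A2 | alternative 1 | 2-bromo-1-fluoro-3,5-bis(methoxymethoxy)benzene | COCOc1cc(F)c(Br)c(OCOC)c1
A3 | alternative 1 | [(8Z,11Z)-heptadeca-8,11-dienyl]magnesium bromide | CCCCC/C=C\C/C=C\CCCCCCC[Mg]Br
A4 | alternative 2 | 5-[(8Z,11Z)-heptadeca-8,11-dienyl]-7-hydroxy-2,2-dimethyl-1,3-benzodioxin-4-one | CCCCC/C=C\C/C=C\CCCCCCCc1cc(O)cc2OC(C)(C)OC(=O)c12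
A5 | alternative 2 | 6-[(12Z,15Z)-2,4-dioxohenicosa-12,15-dienyl]-2,2-dimethyl-1,3-dioxin-4-one | CCCCC/C=C\C/C=C\CCCCCCCC(=O)CC(=O)CC1=CC(=O)OC(C)(C)O1
A6 | alternative 2 | linoleic acid, (9Z,12Z)-octadeca-9,12-dienoic acid | CCCCC/C=C\C/C=C\CCCCCCCC(O)=O
A7 | alternative 3 | 4-tert-butoxy-2-[(8Z,11Z)-heptadeca-8,11-dienyl]-6-hydroxyphenyl acetate | CCCCC/C=C\C/C=C\CCCCCCCc1cc(OC(C)(C)C)cc(O)c1OC(C)=O
A8 | alternative 3 | [(10Z,13Z)-2-(2-diazoacetyl)nonadeca-1,10,13-trienyl] acetate (enol acetate geometry open) | CCCCC/C=C\C/C=C\CCCCCCCC(=COC(C)=O)C(=O)C=[N+]=[N-]
A9 | alternative 3 | tert-butoxyethyne | CC(C)(C)OC#C
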